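Ring B, the 2,4-dibromo-6-aryloxyphenol ring, is disconnected at C1–C2 and C5–C6. Its carbons C2(Br)–C3(H)–C4(Br)–C5(H) reproduce C3–C4–C5–C6 of 3,5-dibromo-2-pyrone, and the two oxygen-bearing carbons C1(OH) and C6(OAr) are the two carbons of an aryloxy ketene acetal. One operation, a [4+2] cycloaddition followed by loss of CO2 and of silanol, should form both C–C bonds, close ring B as an arene and put all six of its substituents in place. The precursor is the bis(trimethylsilyl) ketene acetal of (2,3,4,5-tetrabromo-6-methoxyphenoxy)acetic acid, reached from guaiacol; its partner, the dibromopyrone, comes from coumalic acid.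

Key step: step 5

Remark: the target contains no stereogenic element, so it is one achiral compound and no step has to set configuration; ring B is numbered as a phenol (C1 bears OH, C6 bears the aryloxy group).

Step 1
Reactants: 1 coumalic acid (2-oxo-2H-pyran-5-carboxylic acid)
Product: 2 3,5-dibromo-2H-pyran-2-one
Conditions: NBS (2.5 equiv), LiOAc, MeCN–H2O, rt
Reagents that add atoms: N-bromosuccinimide, O=C1CCC(=O)N1Br
Why: Bromodecarboxylation, in which NBS brominates the nucleophilic C3 of the pyrone and attacks C5 ipso to the carboxylate, which leaves as CO2 (a Hunsdiecker-type halodecarboxylation), is an established one-flask access to this pyrone.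

Step 2
Reactants: 3 guaiacol (2-methoxyphenol)
Product: 4 2,3,4,5-tetrabromo-6-methoxyphenol (tetrabromoguaiacol)
Conditions: Br2 (5 equiv), Fe powder (cat.), CH2Cl2, 0 °C → reflux; aq. NaHSO3
Reagents that add atoms: bromine, BrBr
Why: Electrophilic aromatic substitution, in which OH and OMe activate all four free ring positions and FeBr3 formed in the flask drives the last bromination next to OMe, raises no regiochemical question because every ring hydrogen is replaced.

Step 3
Reactants: 4 2,3,4,5-tetrabromo-6-methoxyphenol; 5 ethyl bromoacetate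
Product: 7 2-(2,3,4,5-tetrabromo-6-methoxyphenoxy)acetic acid, via ethyl ester 6 (not isolated)
Conditions: K2CO3, MeCN, 60 °C; then LiOH, THF–H2O, rt; then 1 M HCl
Reagents that add atoms: lithium hydroxide, [Li+].[OH-] (its oxygen becomes the acid OH)
Why: Williamson ether synthesis followed by saponification, in which the acidic tetrabromophenol is fully deprotonated by carbonate, its phenoxide displaces the primary carbonyl-activated bromide by SN2, and hydroxide then cleaves only the ethyl ester.

Step 4
Reactants: 7 2-(2,3,4,5-tetrabromo-6-methoxyphenoxy)acetic acid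
Product: 9 1,1-bis(trimethylsilyloxy)-2-(2,3,4,5-tetrabromo-6-methoxyphenoxy)ethene, via trimethylsilyl ester 8 (not isolated)
Conditions: TMSCl, Et3N, THF, 0 °C → rt; then TMSCl, LiHMDS, THF, −78 → 0 °C; evaporation, dry pentane, filtration under Ar; used at once
Reagents that add atoms: chlorotrimethylsilane, C[Si](C)(C)Cl
Why: Silyl ester formation followed by amide-base enolisation with O-silylation of the enolate in the flask (Ainsworth-type synthesis of bis(silyl) ketene acetals) should work because the aryloxy group acidifies the α-hydrogens, ring A has no hydrogen that could be metalated, and two identical silyloxy groups leave no alkene geometry to control.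

Step 5
Reactants: 9 1,1-bis(trimethylsilyloxy)-2-(2,3,4,5-tetrabromo-6-methoxyphenoxy)ethene; 2 3,5-dibromo-2H-pyran-2-one
Product: 12 [2,4-dibromo-6-(2,3,4,5-tetrabromo-6-methoxyphenoxy)phenoxy]trimethylsilane, via bridged lactone 10 (not isolated), via cyclohexadiene 11 (not isolated)
Conditions: PhMe, 2,6-di-tert-butyl-4-methylpyridine (cat.), 60 → 110 °C, sealed tube, Ar; evaporation
Reagents that add atoms: none
Why: The electron-poor pyrone 2 acts as the diene in a polar, asynchronous inverse-electron-demand Diels–Alder reaction in which the aryloxy-bearing carbon of 9, the nucleophilic terminus of the ketene acetal, bonds to C6 of 2 and the acetal carbon then bonds to C3, giving bridged lactone 10. Retro-[4+2] loss of CO2 from 10 gives cyclohexadiene 11, and 1,2-elimination of trimethylsilanol from 11 (hydrogen from the aryloxy carbon, silyloxy from the acetal carbon) gives the arene. The closest known reaction type is the Diels–Alder/decarboxylation/alcohol-elimination benzannulation of 2-pyrones with ketene acetals and 1,1,2-trialkoxyethenes, together with the cycloadditions of 3,5-dibromo-2-pyrone with electron-rich alkenes. Ring B is closed as a six-membered carbocycle in an intermolecular [4+2] mode, both new ring bonds being C–C bonds, and no stereocentre survives because those of 10 and 11 are erased on aromatisation. The step needs head-to-tail regioselectivity, secured by the match of the most nucleophilic carbon of 9 with C6, the most electrophilic diene terminus of 2, and it needs loss of silanol and not of the aryloxide, secured because the acetal carbon has no hydrogen and two identical OSiMe3 groups while the only removable hydrogen sits on the aryloxy carbon.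

Step 6
Reactants: 12 [2,4-dibromo-6-(2,3,4,5-tetrabromo-6-methoxyphenoxy)phenoxy]trimethylsilane
Product: 13 2,4-dibromo-6-(2,3,4,5-tetrabromo-6-methoxyphenoxy)phenol (target)
Conditions: 1 M HCl, THF, rt
Reagents that add atoms: none
Why: Acid-catalysed hydrolysis of an aryl trimethylsilyl ether should leave the diaryl ether, the methyl ether and the six C–Br bonds untouched.

Compound list
1 | coumalic acid (2-oxo-2H-pyran-5-carboxylic acid) | O=C(O)c1ccc(=O)oc1 | starting material
2 | 3,5-dibromo-2H-pyran-2-one | O=C1OC=C(Br)C=C1Br | intermediate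
3 | guaiacol (2-methoxyphenol) | COc1ccccc1O | starting material
4 | 2,3,4,5-tetrabromo-6-methoxyphenol | COc1c(Br)c(Br)c(Br)c(Br)c1O | intermediate
5 | ethyl bromoacetate | CCOC(=O)CBr | starting material
6 | ethyl 2-(2,3,4,5-tetrabromo-6-methoxyphenoxy)acetate | COc1c(Br)c(Br)c(Br)c(Br)c1OCC(=O)OCC | intermediate
7 | 2-(2,3,4,5-tetrabromo-6-methoxyphenoxy)acetic acid | COc1c(Br)c(Br)c(Br)c(Br)c1OCC(=O)O | intermediate
8 | trimethylsilyl 2-(2,3,4,5-tetrabromo-6-methoxyphenoxy)acetate | COc1c(Br)c(Br)c(Br)c(Br)c1OCC(=O)O[Si](C)(C)C | intermediate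
9 | 1,1-bis(trimethylsilyloxy)-2-(2,3,4,5-tetrabromo-6-methoxyphenoxy)ethene | COc1c(Br)c(Br)c(Br)c(Br)c1OC=C(O[Si](C)(C)C)O[Si](C)(C)C | intermediate
10 | 4,7-dibromo-6-(2,3,4,5-tetrabromo-6-methoxyphenoxy)-5,5-bis(trimethylsilyloxy)-2-oxabicyclo[2.2.2]oct-7-en-3-one (racemic, endo/exo mixture, stereocentres erased later in step 5) | COc1c(Br)c(Br)c(Br)c(Br)c1OC1C2OC(=O)C(Br)(C=C2Br)C1(O[Si](C)(C)C)O[Si](C)(C)C | intermediate
11 | 1,3-dibromo-5-(2,3,4,5-tetrabromo-6-methoxyphenoxy)-6,6-bis(trimethylsilyloxy)cyclohexa-1,3-diene (racemic, stereocentre erased later in step 5) | COc1c(Br)c(Br)c(Br)c(Br)c1OC1C=C(Br)C=C(Br)C1(O[Si](C)(C)C)O[Si](C)(C)C | intermediate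
12 | [2,4-dibromo-6-(2,3,4,5-tetrabromo-6-methoxyphenoxy)phenoxy]trimethylsilane | COc1c(Br)c(Br)c(Br)c(Br)c1Oc1cc(Br)cc(Br)c1O[Si](C)(C)C | intermediate
13 | 2,4-dibromo-6-(2,3,4,5-tetrabromo-6-methoxyphenoxy)phenol | COc1c(Br)c(Br)c(Br)c(Br)c1Oc1cc(Br)cc(Br)c1O | target

Total step count: 6. Longest linear sequence: 5 steps (steps 2, 3, 4, 5 and 6, from guaiacol 3 to 13); step 1 is a one-step side branch.

Steps most likely to fail

Step 5. Three processes could defeat it. The first bond formation could stay a Mukaiyama–Michael addition at C6, followed by silyl transfer and opening of the pyrone instead of ring closure. Adventitious proton sources could hydrolyse the ketene acetal before it reacts. Aromatisation could be diverted by ionisation and loss of the tetrabromoaryloxide. The fallback sets out from 4 and comes back at 13, building ring B from a preformed benzene ring. Phenol 4 is arylated by SNAr with 2-fluorobenzaldehyde (Cs2CO3, DMAc, 120 °C) to 2-(2,3,4,5-tetrabromo-6-methoxyphenoxy)benzaldehyde F1. Baeyer–Villiger (Dakin-type) oxidation with mCPBA in CH2Cl2 gives 2-(2,3,4,5-tetrabromo-6-methoxyphenoxy)phenyl formate F2, which K2CO3 in MeOH cleaves to 2-(2,3,4,5-tetrabromo-6-methoxyphenoxy)phenol F3. Br2 (2 equiv) in AcOH then brominates ortho and para to the free hydroxyl, which should give 13 directly.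

Step 4. Enolisation could be incomplete, the lithium enolate could be silylated on carbon or collapse to a ketene by loss of lithium trimethylsilanolate, and the bis(trimethylsilyl) acetal, which cannot be distilled, could hydrolyse while the salts are removed. The fallback sets out from 7 and comes back at 13; it replaces the lithium enolate by amine/silyl triflate soft enolisation and the labile silyl groups by robust ones. Acid 7 with TBSCl and imidazole in DMF gives tert-butyldimethylsilyl 2-(2,3,4,5-tetrabromo-6-methoxyphenoxy)acetate F4. TBSOTf and Et3N in CH2Cl2 convert it into 1,1-bis(tert-butyldimethylsilyloxy)-2-(2,3,4,5-tetrabromo-6-methoxyphenoxy)ethene F5, which can be filtered through basic alumina and stored. Heating F5 with 2 in toluene should lead, through 4,7-dibromo-6-(2,3,4,5-tetrabromo-6-methoxyphenoxy)-5,5-bis(tert-butyldimethylsilyloxy)-2-oxabicyclo[2.2.2]oct-7-en-3-one F6 and 1,3-dibromo-5-(2,3,4,5-tetrabromo-6-methoxyphenoxy)-6,6-bis(tert-butyldimethylsilyloxy)cyclohexa-1,3-diene F7, to tert-butyl[2,4-dibromo-6-(2,3,4,5-tetrabromo-6-methoxyphenoxy)phenoxy]dimethylsilane F8. TBAF in THF then cleaves F8 to 13.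

Step 2. The fourth bromination, at the carbon flanked by OMe and Br, could stall at the tribromo stage, and forcing it could oxidise the free phenol or let HBr cleave the methyl ether. The fallback avoids aromatic bromination altogether. It leaves the route at 3, which it replaces by purchased tetrabromocatechol (3,4,5,6-tetrabromobenzene-1,2-diol, Oc1c(O)c(Br)c(Br)c(Br)c1Br), and comes back at 4. Mono-O-methylation of this symmetric diol with MeI (1 equiv) and Li2CO3 in DMF relies on the large gap between its two pKa values and should give 4, with any dimethyl ether removed by base extraction.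

Further compounds
F1 | step 5 | 2-(2,3,4,5-tetrabromo-6-methoxyphenoxy)benzaldehyde | COc1c(Br)c(Br)c(Br)c(Br)c1Oc1ccccc1C=O
F2 | step 5 | 2-(2,3,4,5-tetrabromo-6-methoxyphenoxy)phenyl formate | COc1c(Br)c(Br)c(Br)c(Br)c1Oc1ccccc1OC=O
F3 | step 5 | 2-(2,3,4,5-tetrabromo-6-methoxyphenoxy)phenol | COc1c(Br)c(Br)c(Br)c(Br)c1Oc1ccccc1O
F4 | step 4 | tert-butyldimethylsilyl 2-(2,3,4,5-tetrabromo-6-methoxyphenoxy)acetate | COc1c(Br)c(Br)c(Br)c(Br)c1OCC(=O)O[Si](C)(C)C(C)(C)C
F5 | step 4 | 1,1-bis(tert-butyldimethylsilyloxy)-2-(2,3,4,5-tetrabromo-6-methoxyphenoxy)ethene | COc1c(Br)c(Br)c(Br)c(Br)c1OC=C(O[Si](C)(C)C(C)(C)C)O[Si](C)(C)C(C)(C)C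
F6 | step 4 | 4,7-dibromo-6-(2,3,4,5-tetrabromo-6-methoxyphenoxy)-5,5-bis(tert-butyldimethylsilyloxy)-2-oxabicyclo[2.2.2]oct-7-en-3-one | COc1c(Br)c(Br)c(Br)c(Br)c1OC1C2OC(=O)C(Br)(C=C2Br)C1(O[Si](C)(C)C(C)(C)C)O[Si](C)(C)C(C)(C)C
F7 | step 4 | 1,3-dibromo-5-(2,3,4,5-tetrabromo-6-methoxyphenoxy)-6,6-bis(tert-butyldimethylsilyloxy)cyclohexa-1,3-diene | COc1c(Br)c(Br)c(Br)c(Br)c1OC1C=C(Br)C=C(Br)C1(O[Si](C)(C)C(C)(C)C)O[Si](C)(C)C(C)(C)C
F8 | step 4 | tert-butyl[2,4-dibromo-6-(2,3,4,5-tetrabromo-6-methoxyphenoxy)phenoxy]dimethylsilane | COc1c(Br)c(Br)c(Br)c(Br)c1Oc1cc(Br)cc(Br)c1O[Si](C)(C)C(C)(C)C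
F0 | step 2 | none | none
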